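**Assumption:** the target has no stereocentre and no stereogenic double bond, so it is achiral and "single enantiomer" needs no stereocontrol; compounds 1 and 5 are taken as catalogue compounds.

**Retrosynthetic overview**
1. Target ⇐ removal of a 3'-O-pivalate; the 6-OH comes from ortho-oxygenation of the 5-OH phenol (IBX to the 5,6-quinone, then reduction).
2. 5-OH ⇐ carbonyl-directed, ruthenium-catalysed C5–H hydroxylation of a plain 7,8-dimethoxyflavone, so both hydroxyls of ring A are installed late instead of being carried in a hexasubstituted acetophenone.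
3. Ring C ⇐ rhodium-catalysed aldehyde C–H acylmethylation and cyclodehydration of 2-hydroxy-3,4-dimethoxybenzaldehyde with an aroyl sulfoxonium ylide (no chalcone, no Baker–Venkataraman).
4. Ylide ⇐ isovanillic acid (pivaloylation, acid chloride, sulfoxonium methylide).
5. Rings A and B are bought; ring C is the only ring formed (step 3).

**Step 1**
Reactants: 1 3-hydroxy-4-methoxybenzoic acid (isovanillic acid)
Product: 2 4-methoxy-3-(pivaloyloxy)benzoic acid
Conditions: PivCl (1.2 equiv), NaOH (2 M aq, 2.5 equiv), THF, 0 °C to rt; then 2 M HCl to pH 2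
Reagents that add atoms: pivaloyl chloride CC(C)(C)C(=O)Cl
Why: Schotten–Baumann O-acylation of the phenoxide gives the hindered aryl pivalate (acid-, oxidant- and ylide-tolerant), while any mixed anhydride at the carboxylate hydrolyses back in the aqueous base; no stereocentre.

**Step 2**
Reactants: 2 4-methoxy-3-(pivaloyloxy)benzoic acid
Product: 4 dimethylsulfoxonium 2-[4-methoxy-3-(pivaloyloxy)phenyl]-2-oxoethylide, via acid chloride 3 (not isolated)
Conditions: (COCl)2 (1.3 equiv), DMF (cat.), CH2Cl2, 0 °C to rt, evaporate; then add to Me3S(O)I (2.3 equiv)/KOtBu (2.2 equiv) pre-refluxed in THF, 0 °C to rt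
Reagents that add atoms: oxalyl chloride O=C(Cl)C(=O)Cl (gives only the Cl of 3); trimethylsulfoxonium iodide C[S+](C)(C)=O.[I-]
Why: Corey–Chaykovsky-type C-acylation of dimethylsulfoxonium methylide by the acid chloride, with the second equivalent of methylide deprotonating the acylsulfoxonium salt to the stabilised ylide, is far faster at 0 °C than attack on the hindered aryl pivalate; no stereocentre.

**Step 3**
Reactants: 4 dimethylsulfoxonium 2-[4-methoxy-3-(pivaloyloxy)phenyl]-2-oxoethylide; 5 2-hydroxy-3,4-dimethoxybenzaldehyde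
Product: 7 7,8-dimethoxy-2-[4-methoxy-3-(pivaloyloxy)phenyl]chromen-4-one, via 1,3-diketone 6 (not isolated)
Conditions: [Cp*RhCl2]2 (2.5 mol %), AgSbF6 (10 mol %), NaOAc (30 mol %), 4 (1.2 equiv), DCE, 80 °C; then TsOH·H2O (20 mol %), 80 °C
Reagents that add atoms: none
Why: Phenoxide-directed aldehyde C–H activation by trivalent rhodium gives a five-membered acyl rhodacycle, carbene transfer from the sulfoxonium ylide (loss of DMSO) and migratory insertion give the 1-(2-hydroxyaryl)-3-aryl-1,3-dione after protodemetalation, and acid-catalysed cyclodehydration closes the 4-pyranone (C–H acylmethylation/annulation); no stereocentre.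

**Step 4**
Reactants: 7 7,8-dimethoxy-2-[4-methoxy-3-(pivaloyloxy)phenyl]chromen-4-one
Product: 9 5-hydroxy-7,8-dimethoxy-2-[4-methoxy-3-(pivaloyloxy)phenyl]chromen-4-one, via 5-trifluoroacetate 8 (not isolated)
Conditions: [RuCl2(p-cymene)]2 (5 mol %), PhI(OCOCF3)2 (1.5 equiv), TFA/TFAA (3:1), 80 °C; then MeOH/aq NaHCO3, rt
Reagents that add atoms: [bis(trifluoroacetoxy)iodo]benzene O=C(OI(OC(=O)C(F)(F)F)c1ccccc1)C(F)(F)F
Why: Ketone-directed C–H oxygenation: the C4 carbonyl steers carboxylate-assisted ruthenation by divalent ruthenium to the unhindered peri C5–H (five-membered ruthenacycle), the hypervalent iodine oxidant raises the metal to tetravalent ruthenium, and C–O reductive elimination gives the aryl trifluoroacetate, which resists over-oxidation and hydrolyses on work-up, while the protonated flavone and the pivalate keep ring B inert; no stereocentre.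

**Step 5**
Reactants: 9 5-hydroxy-7,8-dimethoxy-2-[4-methoxy-3-(pivaloyloxy)phenyl]chromen-4-one
Product: 11 5,6-dihydroxy-7,8-dimethoxy-2-[4-methoxy-3-(pivaloyloxy)phenyl]chromen-4-one, via ortho-quinone 10 (not isolated)
Conditions: IBX (1.2 equiv), DMF, rt, dark; then Na2S2O4 (3 equiv), H2O, rt
Reagents that add atoms: IBX (2-iodoxybenzoic acid) O=C1OI(=O)(O)c2ccccc12
Why: IBX phenol-to-ortho-quinone oxidation: the phenol binds the pentavalent iodine centre and oxygen is delivered intramolecularly to the only free ortho carbon (C6, activated by the 7-OMe), giving the 5,6-quinone that dithionite reduces at once to the catechol, while the only other phenolic oxygen in the molecule is masked as the pivalate; no stereocentre.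

**Step 6**
Reactants: 11 5,6-dihydroxy-7,8-dimethoxy-2-[4-methoxy-3-(pivaloyloxy)phenyl]chromen-4-one
Product: 12 5,6,3'-trihydroxy-7,8,4'-trimethoxyflavone (target)
Conditions: K2CO3 (3 equiv), degassed MeOH, Ar, rt to 40 °C; then 1 M HCl to pH 3
Reagents that add atoms: none
Why: Base-mediated transesterification (methanolysis) of the aryl pivalate, driven by the phenoxide leaving group, frees the 3'-OH without touching the methyl ethers or the pyranone, and exclusion of air protects the catechol; no stereocentre.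

**Compound list**
1 | 3-hydroxy-4-methoxybenzoic acid (isovanillic acid) | COc1ccc(C(=O)O)cc1O | starting material
2 | 4-methoxy-3-(pivaloyloxy)benzoic acid | COc1ccc(C(=O)O)cc1OC(=O)C(C)(C)C | intermediate
3 | 4-methoxy-3-(pivaloyloxy)benzoyl chloride | COc1ccc(C(=O)Cl)cc1OC(=O)C(C)(C)C | intermediate (not isolated)
4 | dimethylsulfoxonium 2-[4-methoxy-3-(pivaloyloxy)phenyl]-2-oxoethylide | COc1ccc(C(=O)C=S(C)(C)=O)cc1OC(=O)C(C)(C)C | intermediate
5 | 2-hydroxy-3,4-dimethoxybenzaldehyde | COc1ccc(C=O)c(O)c1OC | starting material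
6 | 1-(2-hydroxy-3,4-dimethoxyphenyl)-3-[4-methoxy-3-(pivaloyloxy)phenyl]propane-1,3-dione | COc1ccc(C(=O)CC(=O)c2ccc(OC)c(OC(=O)C(C)(C)C)c2)c(O)c1OC | intermediate (not isolated)
7 | 7,8-dimethoxy-2-[4-methoxy-3-(pivaloyloxy)phenyl]chromen-4-one | COc1ccc(-c2cc(=O)c3ccc(OC)c(OC)c3o2)cc1OC(=O)C(C)(C)C | intermediate
8 | 7,8-dimethoxy-2-[4-methoxy-3-(pivaloyloxy)phenyl]-4-oxochromen-5-yl trifluoroacetate | COc1ccc(-c2cc(=O)c3c(OC(=O)C(F)(F)F)cc(OC)c(OC)c3o2)cc1OC(=O)C(C)(C)C | intermediate (not isolated)
9 | 5-hydroxy-7,8-dimethoxy-2-[4-methoxy-3-(pivaloyloxy)phenyl]chromen-4-one | COc1ccc(-c2cc(=O)c3c(O)cc(OC)c(OC)c3o2)cc1OC(=O)C(C)(C)C | intermediate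
10 | 7,8-dimethoxy-2-[4-methoxy-3-(pivaloyloxy)phenyl]chromene-4,5,6-trione | COC1=C(OC)C2=C(C(=O)C=C(c3ccc(OC)c(OC(=O)C(C)(C)C)c3)O2)C(=O)C1=O | intermediate (not isolated)
11 | 5,6-dihydroxy-7,8-dimethoxy-2-[4-methoxy-3-(pivaloyloxy)phenyl]chromen-4-one | COc1ccc(-c2cc(=O)c3c(O)c(O)c(OC)c(OC)c3o2)cc1OC(=O)C(C)(C)C | intermediate
12 | 5,6,3'-trihydroxy-7,8,4'-trimethoxyflavone | COc1ccc(-c2cc(=O)c3c(O)c(O)c(OC)c(OC)c3o2)cc1O | target

**Total step count:** 6.
**Longest linear sequence:** 6 steps (1 → 2 → 4 → 7 → 9 → 11 → 12); aldehyde 5 enters at step 3.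

**Three steps most likely to fail, with fallbacks**

Step 5 (IBX ortho-oxygenation) is the riskiest, because the 5-OH is hydrogen-bonded to the C4 carbonyl and may not bind the iodine reagent. The fallback sets out from 9 and installs the oxygen through a carbon substituent. Duff formylation (hexamethylenetetramine, TFA, 80 °C, then aq HCl) at C6, the only free position of ring A, gives 6-formyl-5-hydroxy-7,8-dimethoxy-2-[4-methoxy-3-(pivaloyloxy)phenyl]chromen-4-one F5. Dakin-type Baeyer–Villiger oxidation of this ortho-hydroxy aldehyde (mCPBA, CH2Cl2, 0 °C to rt) gives 5-hydroxy-7,8-dimethoxy-2-[4-methoxy-3-(pivaloyloxy)phenyl]-4-oxochromen-6-yl formate F6. Brief methanolysis of the formate (KHCO3, MeOH, 0 °C) leaves the pivalate in place and comes back to the route at 11.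

Step 4 (ruthenium C5–H hydroxylation) may suffer from oxidation of the electron-rich ring A by the iodine oxidant or from slow ruthenation. The fallback carries the C5 oxygen in from the start. It sets out from ylide 4, which is coupled under the step 3 conditions with 2-hydroxy-3,4,6-trimethoxybenzaldehyde F3 to give 5,7,8-trimethoxy-2-[4-methoxy-3-(pivaloyloxy)phenyl]chromen-4-one F4. BCl3 (1.2 equiv, CH2Cl2, −78 to 0 °C) then cleaves only the 5-O-methyl ether, which is chelated to the C4 carbonyl, and the route is rejoined at 9.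

Step 3 (rhodium annulation) may fail through ylide self-coupling or sluggish aldehyde C–H activation. The fallback uses the classical acyl-transfer logic as insurance only. It sets out from acid chloride 3 (made from 2 as in step 2), which acylates 2'-hydroxy-3',4'-dimethoxyacetophenone F1 (pyridine, DMAP cat., CH2Cl2, 0 °C to rt) to give 6-acetyl-2,3-dimethoxyphenyl 4-methoxy-3-(pivaloyloxy)benzoate F2. A Baker–Venkataraman O-to-C acyl shift (LiN(SiMe3)2, THF, −78 to 0 °C) converts F2 into diketone 6, where the route is rejoined; TsOH closes 6 to 7 as in step 3.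

**Further compounds**
F1 | step 3 | 2'-hydroxy-3',4'-dimethoxyacetophenone | CC(=O)c1ccc(OC)c(OC)c1O
F2 | step 3 | 6-acetyl-2,3-dimethoxyphenyl 4-methoxy-3-(pivaloyloxy)benzoate | CC(=O)c1ccc(OC)c(OC)c1OC(=O)c1ccc(OC)c(OC(=O)C(C)(C)C)c1
F3 | step 4 | 2-hydroxy-3,4,6-trimethoxybenzaldehyde | COc1cc(OC)c(C=O)c(O)c1OC
F4 | step 4 | 5,7,8-trimethoxy-2-[4-methoxy-3-(pivaloyloxy)phenyl]chromen-4-one | COc1ccc(-c2cc(=O)c3c(OC)cc(OC)c(OC)c3o2)cc1OC(=O)C(C)(C)C
F5 | step 5 | 6-formyl-5-hydroxy-7,8-dimethoxy-2-[4-methoxy-3-(pivaloyloxy)phenyl]chromen-4-one | COc1ccc(-c2cc(=O)c3c(O)c(C=O)c(OC)c(OC)c3o2)cc1OC(=O)C(C)(C)C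
F6 | step 5 | 5-hydroxy-7,8-dimethoxy-2-[4-methoxy-3-(pivaloyloxy)phenyl]-4-oxochromen-6-yl formate | COc1ccc(-c2cc(=O)c3c(O)c(OC=O)c(OC)c(OC)c3o2)cc1OC(=O)C(C)(C)C
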